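A small charge of free catalyst, 5.2 mol% of the starting material and far less than it, has to make the product here, so I write the balance of the catalyst.

| flask | starting material | reagent | free catalyst | time | remark |
|---|---|---|---|---|---|
| elm | 0.50 mM | 1.20 equiv | 5.2 mol% | 20 s | a closed flask charged with all of it at once and left for 20 s |
| cedar | 0.50 mM | 1.20 equiv | 5.2 mol% |  | one stirred flow tank at steady state, fed with the mixture as stated, mean residence time 100 s |
| birch | 0.50 mM | 1.20 equiv | 5.2 mol% |  | a single well-mixed tank run continuously and read at steady state, 20 s in it on average |
| maple | 0.50 mM (fed, over 10.0 s) | 1.20 equiv | 5.2 mol% | 20 s | all but starting material at the start; starting material goes in evenly over 10.0 s, the run ends at 20 s |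

    catalyst intermediate C → free catalyst + product (k1 = 1.0 s⁻¹)
    catalyst intermediate B ⇌ by-product + catalyst intermediate C (K2 = 0.0048 M, k2 = 0.18 s⁻¹)
    reagent + free catalyst → catalyst intermediate A (k3 = 3800 M⁻¹ s⁻¹)
    starting material + catalyst intermediate A ⇌ catalyst intermediate B (K4 = 15000 M⁻¹, k4 = 7300 M⁻¹ s⁻¹)

- the set-up with the highest amount of product at the outlet or at the end, in percent of the starting material put in ("none" if the first two lie within 2 percentage points) (elm / cedar / birch / maple / none)
- amount of product at the outlet or at the end, in percent of the starting material put in, elm
- amount of product at the outlet or at the end, in percent of the starting material put in, cedar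
- amount of product at the outlet or at the end, in percent of the starting material put in, birch
- amount of product at the outlet or at the end, in percent of the starting material put in, maple

- the stated concentrations are those of everything mixed, before any reaction; amounts are the same in each set-up
- the feed brings no volume worth counting
- run time (elm): 20 s

Suppose the cycle turns at a steady flux. Each form of the catalyst then holds that flux times its waiting time, and the forms together hold the charge, so the flux is the catalyst charge divided by the cycle time, the sum of the waits. At the charged concentrations, free catalyst waits 0.439 s, catalyst intermediate C 1.00 s and catalyst intermediate B 5.56 s. Catalyst intermediate A waits 0.274 s per attempt and needs 3.70 attempts, because catalyst intermediate B falls back at 0.487 s⁻¹, faster than the 0.18 s⁻¹ at which it goes on. I drop the return from catalyst intermediate C: even with by-product at the level of the whole charge it runs at 0.0187 s⁻¹, much slower than the 1.0 s⁻¹ forward. The cycle time comes to 8.01 s.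

Loading times time over cycle time is 13.0% for a stay of 20 s. I call this the turnover share: the part of the starting material the catalyst can pass through at its opening pace. Elm and maple run for that time and birch holds its mixture that long on average, so the share gives the three of them one figure, and I expect each to fall somewhat short of it. For cedar, with 100 s in the tank on average, it gives 64.9%, much more. One number is not enough there, though, since a conversion that high leaves the tank thinner than the feed. Reckoning the cycle at those thinner levels gives 10.4 s and a share of 50.0%. That overcorrects, so I place cedar between the two figures.

The forecast names cedar, with 11.9% for elm, 52% for cedar, 11.6% for birch and 10.4% for maple. It reasons from the same cycle, “so B is the resting state”, and my 13.0% is higher than its elm figure, which counts turnovers “after the lag”.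

The simulation gives 11.8% for elm, 52.3% for cedar, 11.7% for birch and 10.4% for maple, and cedar leads.

Cedar's lead comes from the back-mixing and the longer stay: without them the same charge gives 11.8% in place of 52.3%. Its 52.3% lies above my corrected 50.0% and below the opening 64.9%. Elm reaches 90.8% of its turnover share of 13.0%. A neighbouring flask, like elm but with 2.1 mol% of free catalyst, has a share of 5.24% and gives 4.83%, which is 92.1% of it.

The numbers of this flask are made up, and the outcome is calculated.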